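**Plan**

- Retrosynthesis: cut the C1–O coumarate ester, take both aldehydes back to the 11,12-diol, remove the C12 oxygen (allylic oxidation) and cut C9–C11 (carbonylation of a C9 dienyl triflate). This leaves 11-nordrim-7-ene-1,9-dione, which is cut at C3–C4 (radical conjugate cyclisation), then at C10–C1 (aldol) and C10–CH3 (alkylation).
- Enabling feature: ring B (C5–C10) of the target is (R)-carvone. The carvone carbonyl is C9, its methyl-bearing alkene is C7=C8 with C12, its stereocentre is C5, and the central isopropenyl carbon is C4, which lacks only one hydrogen and the C3–C4 bond to become the gem-dimethyl quaternary carbon.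
- Forward: ring B is bought; C10 is made quaternary (methyl, then a C1–C3 acryloyl unit); ring A closes by C3–C4 bond formation; C11 is added by carbonylation, C12 is oxidised, the coumarate is attached, and the dialdehyde is released last.
- Stereochemistry: C5 comes from carvone; C10 is set by attack of acrolein anti to the isopropenyl group, which also fixes the trans ring fusion; C1 by axial hydride delivery; C9 by α-face protonation of a dienolate; the E-alkene comes with 4-hydroxycinnamic acid.

Key step: step 4

Remark: drimane numbering is used for all bicyclic compounds (ring A = C1–C5, C10; ring B = C5–C10; gem-dimethyl on C4; angular methyl on C10; C12 on C8; C11 on C9). The target is read as the 1β-(E)-p-coumarate of polygodial with 5α-H, 9α-H (9β-CHO) and 10β-CH3. Step 10 is written for the aldehyde; any C12 alcohol formed beside it would be converted to the same diol in step 11.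

**Route**

Step 1
Reactants: 1 (R)-carvone; 2 iodomethane
Product: 4 6-methylcarvone as its C6 epimer mixture, via lithium dienolate 3 (not isolated)
Conditions: LDA, THF, −78 °C; MeI, −78 → 0 °C
Reagents that add atoms: iodomethane (2), CI
Why: Kinetic deprotonation of the enone gives the cross-conjugated α′-enolate, and its alkylation with iodomethane at C6 is a standard enolate alkylation of carvone; the C6 configuration is irrelevant because this carbon is enolised again in step 2.

Step 2
Reactants: 4 6-methylcarvone; 5 acrolein
Product: 7 (5S,6R)-6-(1-hydroxyprop-2-en-1-yl)-2,6-dimethyl-5-(prop-1-en-2-yl)cyclohex-2-en-1-one (carbinol epimers), via lithium enolate 6 (not isolated)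
Conditions: LDA, THF, −78 → 0 → −78 °C; acrolein, −78 °C; AcOH quench at −78 °C
Reagents that add atoms: acrolein (5), C=CC=O
Why: In this lithium aldol addition the tetrasubstituted enolate attacks the aldehyde carbon of acrolein (1,2) on the face opposite the neighbouring isopropenyl group, as in the known second alkylations of 6-methylcarvone, so the new quaternary carbon (C10) carries the three-carbon chain trans and the methyl cis to isopropenyl; the cold acidic quench suppresses retro-aldol and the carbinol centre is removed in step 3.

Step 3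
Reactants: 7 aldol adduct
Product: 8 (5S,6R)-6-acryloyl-2,6-dimethyl-5-(prop-1-en-2-yl)cyclohex-2-en-1-one (acryloyl trans to isopropenyl)
Conditions: Dess–Martin periodinane, CH2Cl2, 0 °C → rt; used at once
Reagents that add atoms: none
Why: Dess–Martin oxidation of the secondary allylic alcohol runs without base, so the β-hydroxy ketone cannot undergo retro-aldol and the vinyl ketone is not exposed to nucleophiles.

Step 4
Reactants: 8 6-acryloyl-6-methylcarvone
Product: 9 11-nordrim-7-ene-1,9-dione (trans-fused; 5α-H; 10β-CH3)
Conditions: Fe(acac)3 (0.3 equiv), PhSiH3 (2.5 equiv), EtOH/ethylene glycol 5:1, 0.02 M, 60 °C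
Reagents that add atoms: none
Why: An iron hydride formed from Fe(acac)3 and phenylsilane transfers a hydrogen atom to the terminal CH2 of the electron-rich isopropenyl group (Markovnikov), which creates the second C4 methyl and a nucleophilic tertiary radical at C4; this radical adds to the unsubstituted β-carbon C3 of the acryloyl group, and the α-keto radical at C2 is reduced to the enolate and protonated by the solvent. The closest known reaction type is the iron-catalysed hydrogen-atom-transfer reductive coupling of unactivated alkenes with enones (a radical Giese addition), including intramolecular cases that build quaternary carbons. Ring A closes in the 6-endo-trig mode, because attack at C3 gives the stabilised α-keto radical whereas 5-exo attack at C2 would be polarity-mismatched and give a primary radical. No new stereocentre is formed (C4 carries two methyl groups); the trans ring fusion is already contained in 8, where the acryloyl group on C10 and the C4 side chain on C5 are trans and can both lie equatorially on ring B. The step needs hydrogen-atom transfer to the isopropenyl group in preference to the two electron-poor alkenes, and addition to the vinyl ketone and not to the ring enone; the first follows from the preference of the metal hydride for electron-rich unhindered alkenes, the second from the fact that the ring β-carbon C7 could only be reached through a four-membered ring. High dilution limits intermolecular addition to the reactive vinyl ketone.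

Step 5
Reactants: 9 11-nordrim-7-ene-1,9-dione
Product: 10 1β-hydroxy-11-nordrim-7-en-9-one
Conditions: NaBH4 (0.5 equiv), MeOH/CH2Cl2, −78 → −40 °C
Reagents that add atoms: none
Why: Borohydride reduces the saturated C1 ketone faster than the less electrophilic C9 enone, and hydride adds axially from the α-face, anti to the axial C10 methyl, to give the equatorial 1β-alcohol.

Step 6
Reactants: 10 1β-hydroxy-11-nordrim-7-en-9-one
Product: 11 1β-(tert-butyldimethylsilyloxy)-11-nordrim-7-en-9-one
Conditions: TBSOTf, 2,6-lutidine, CH2Cl2, 0 °C → rt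
Reagents that add atoms: tert-butyldimethylsilyl triflate, CC(C)(C)[Si](C)(C)OS(=O)(=O)C(F)(F)F
Why: Silyl triflate with a hindered pyridine base silylates the hindered secondary alcohol without forming the alkoxide, so the β-hydroxy ketone cannot fragment by retro-aldol.

Step 7
Reactants: 11 1β-silyloxy enone
Product: 13 1β-(tert-butyldimethylsilyloxy)-11-nordrima-6,8-dien-9-yl trifluoromethanesulfonate, via potassium dienolate 12 (not isolated)
Conditions: KHMDS, THF, −78 → −40 °C; PhNTf2, −78 → 0 °C
Reagents that add atoms: N-phenylbis(trifluoromethanesulfonimide), O=S(=O)(N(c1ccccc1)S(=O)(=O)C(F)(F)F)C(F)(F)F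
Why: Because C10 is quaternary the enone has no α′-hydrogen, so the base removes a γ-proton at C6 and the extended dienolate is O-sulfonylated (dienyl triflate formation from an enone).

Step 8
Reactants: 13 dienyl triflate
Product: 14 methyl 1β-(tert-butyldimethylsilyloxy)drima-6,8-dien-11-oate
Conditions: Pd(OAc)2 (10 mol%), dppf, CO (1 atm), MeOH, Et3N, DMF, 60 °C
Reagents that add atoms: carbon monoxide, [C-]#[O+]; methanol, CO
Why: Palladium-catalysed alkoxycarbonylation of an alkenyl triflate (oxidative addition, CO insertion, methanolysis) attaches C11 to C9 and tolerates the silyl ether and the diene.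

Step 9
Reactants: 14 dienoate
Product: 16 methyl 1β-(tert-butyldimethylsilyloxy)drim-7-en-11-oate (9α-H; 9β-CO2Me), via lithium ester dienolate 15 (not isolated)
Conditions: Li (2.5 equiv), NH3(l)/THF, t-BuOH (1 equiv), −78 °C; then solid NH4Cl, −78 °C
Reagents that add atoms: none
Why: In this Birch-type dissolving-metal reduction of a conjugated dienoate, two electrons and one proton at the δ-carbon C6 give the ester dienolate, and kinetic protonation at the α-carbon C9 from the α-face, anti to the axial C10 methyl, leaves the double bond at C7 and sets the 9β-ester.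

Step 10
Reactants: 16 Δ7 ester
Product: 17 methyl 1β-(tert-butyldimethylsilyloxy)-12-oxodrim-7-en-11-oate
Conditions: SeO2 (2 equiv), 1,4-dioxane, 90 °C
Reagents that add atoms: selenium dioxide, O=[Se]=O
Why: Selenium dioxide allylic oxidation (ene reaction, then [2,3]-sigmatropic shift) of a trisubstituted alkene attacks the methyl group on the more substituted alkene carbon, here C12, in preference to the tertiary C9–H, and leaves the Δ7 position unchanged.

Step 11
Reactants: 17 12-oxo ester
Product: 18 1β-(tert-butyldimethylsilyloxy)drim-7-ene-11,12-diol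
Conditions: DIBAL-H (6 equiv), CH2Cl2, −78 → 0 °C; Rochelle salt work-up
Reagents that add atoms: none
Why: Hydride reduction takes the ester to the primary alcohol and the enal by 1,2-addition to the allylic alcohol, under cold non-basic conditions that should not epimerise C9 or move the alkene.

Step 12
Reactants: 18 silyloxy diol
Product: 19 drim-7-ene-1β,11,12-triol
Conditions: TBAF, THF, 50 °C
Reagents that add atoms: none
Why: Fluoride-mediated desilylation removes the hindered secondary silyl ether, which has served its purpose once all strongly basic and reducing steps are past.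

Step 13
Reactants: 19 triol
Product: 20 11,12-bis(tert-butyldimethylsilyloxy)drim-7-en-1β-ol
Conditions: TBSCl (2.3 equiv), imidazole, DMF, 0 °C
Reagents that add atoms: tert-butyldimethylsilyl chloride, CC(C)(C)[Si](C)(C)Cl
Why: Silyl chloride with imidazole silylates the two primary hydroxyls far faster than the secondary C1 hydroxyl, which is flanked by the quaternary C10, so C1–OH alone remains free.

Step 14
Reactants: 21 (E)-4-hydroxycinnamic acid
Product: 23 (E)-4-(tert-butyldimethylsilyloxy)cinnamic acid, via bis-silyl derivative 22 (not isolated)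
Conditions: TBSCl (2.4 equiv), imidazole, DMF, rt; then AcOH/THF/H2O, rt
Reagents that add atoms: tert-butyldimethylsilyl chloride, CC(C)(C)[Si](C)(C)Cl
Why: Exhaustive silylation followed by mild aqueous acid hydrolyses only the labile silyl ester and keeps the acid-stable aryl silyl ether.

Step 15
Reactants: 20 bis-silyl alcohol; 23 silyl-protected coumaric acid
Product: 25 11,12-bis(tert-butyldimethylsilyloxy)drim-7-en-1β-yl (E)-4-(tert-butyldimethylsilyloxy)cinnamate, via mixed anhydride 24 (not isolated)
Conditions: 23, 2,4,6-trichlorobenzoyl chloride, Et3N, toluene, rt; then 20, DMAP, toluene, rt → 50 °C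
Reagents that add atoms: none
Why: Yamaguchi esterification, in which DMAP turns the mixed anhydride into a strongly acylating pyridinium species, is the standard way to acylate a hindered secondary alcohol, and it leaves the C1 configuration and the E-alkene unchanged.

Step 16
Reactants: 25 tris-silyl ester
Product: 26 11,12-dihydroxydrim-7-en-1β-yl (E)-4-(tert-butyldimethylsilyloxy)cinnamate
Conditions: CSA (0.2 equiv), MeOH/CH2Cl2 1:1, 0 °C
Reagents that add atoms: none
Why: Acid-catalysed methanolysis cleaves primary alkyl silyl ethers much faster than the aryl silyl ether, and the cold, base-free medium should keep the C1 ester from migrating to O11.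

Step 17
Reactants: 26 diol
Product: 27 11,12-dioxodrim-7-en-1β-yl (E)-4-(tert-butyldimethylsilyloxy)cinnamate
Conditions: (COCl)2, DMSO, CH2Cl2, −78 °C; Et3N, −78 → −20 °C
Reagents that add atoms: none
Why: In the Swern oxidation both alkoxysulfonium salts form before the base is added, so the 1,4-diol goes to the dialdehyde without passing through a lactol, and the low temperature preserves the C9 configuration and the Δ7 alkene; the phenol stays silylated because free phenols react with activated DMSO.

Step 18
Reactants: 27 silyl-protected dialdehyde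
Product: 28 target, 11,12-dioxodrim-7-en-1β-yl (E)-4-hydroxycinnamate
Conditions: TBAF/AcOH (1:1.2), THF, 0 °C
Reagents that add atoms: none
Why: Fluoride cleaves aryl silyl ethers rapidly, and the acetic acid buffer keeps the medium near neutral so that the epimerisable C9 aldehyde and the ester are not touched.

**Compound list**

1 | (R)-carvone, (5R)-2-methyl-5-(prop-1-en-2-yl)cyclohex-2-en-1-one | CC1=CC[C@@H](C(C)=C)CC1=O | starting material
2 | iodomethane | CI | starting material
3 | lithium dienolate of 1 (O–C1=C6) | CC1=CC[C@@H](C(C)=C)C=C1[O-].[Li+] | intermediate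
4 | 6-methylcarvone, (5R)-2,6-dimethyl-5-(prop-1-en-2-yl)cyclohex-2-en-1-one, both C6 epimers | CC1=CC[C@@H](C(C)=C)C(C)C1=O | intermediate
5 | acrolein | C=CC=O | starting material
6 | lithium enolate of 4 (tetrasubstituted C1=C6 enolate) | CC1=CC[C@@H](C(C)=C)C(C)=C1[O-].[Li+] | intermediate
7 | (5S,6R)-6-(1-hydroxyprop-2-en-1-yl)-2,6-dimethyl-5-(prop-1-en-2-yl)cyclohex-2-en-1-one, hydroxyallyl trans and methyl cis to isopropenyl, carbinol epimers | CC1=CC[C@@H](C(C)=C)[C@](C)(C(O)C=C)C1=O | intermediate
8 | (5S,6R)-6-acryloyl-2,6-dimethyl-5-(prop-1-en-2-yl)cyclohex-2-en-1-one, acryloyl trans to isopropenyl | CC1=CC[C@@H](C(C)=C)[C@](C)(C(=O)C=C)C1=O | intermediate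
9 | 11-nordrim-7-ene-1,9-dione (5α-H, 10β-CH3, trans-decalin) | CC1(C)CCC(=O)[C@]2(C)C(=O)C(C)=CC[C@@H]12 | intermediate
10 | 1β-hydroxy-11-nordrim-7-en-9-one | CC1(C)CC[C@@H](O)[C@]2(C)C(=O)C(C)=CC[C@@H]12 | intermediate
11 | 1β-(tert-butyldimethylsilyloxy)-11-nordrim-7-en-9-one | CC1(C)CC[C@@H](O[Si](C)(C)C(C)(C)C)[C@]2(C)C(=O)C(C)=CC[C@@H]12 | intermediate
12 | potassium 1β-(tert-butyldimethylsilyloxy)-11-nordrima-6,8-dien-9-olate | CC1(C)CC[C@@H](O[Si](C)(C)C(C)(C)C)[C@]2(C)C([O-])=C(C)C=C[C@@H]12.[K+] | intermediate
13 | 1β-(tert-butyldimethylsilyloxy)-11-nordrima-6,8-dien-9-yl trifluoromethanesulfonate | CC1(C)CC[C@@H](O[Si](C)(C)C(C)(C)C)[C@]2(C)C(OS(=O)(=O)C(F)(F)F)=C(C)C=C[C@@H]12 | intermediate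
14 | methyl 1β-(tert-butyldimethylsilyloxy)drima-6,8-dien-11-oate | CC1(C)CC[C@@H](O[Si](C)(C)C(C)(C)C)[C@]2(C)C(C(=O)OC)=C(C)C=C[C@@H]12 | intermediate
15 | lithium ester dienolate of 16 (C9=C11 enolate, Δ7) | CC1(C)CC[C@@H](O[Si](C)(C)C(C)(C)C)[C@]2(C)C(=C([O-])OC)C(C)=CC[C@@H]12.[Li+] | intermediate
16 | methyl 1β-(tert-butyldimethylsilyloxy)drim-7-en-11-oate (9α-H) | CC1(C)CC[C@@H](O[Si](C)(C)C(C)(C)C)[C@]2(C)[C@@H](C(=O)OC)C(C)=CC[C@@H]12 | intermediate
17 | methyl 1β-(tert-butyldimethylsilyloxy)-12-oxodrim-7-en-11-oate | CC1(C)CC[C@@H](O[Si](C)(C)C(C)(C)C)[C@]2(C)[C@@H](C(=O)OC)C(C=O)=CC[C@@H]12 | intermediate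
18 | 1β-(tert-butyldimethylsilyloxy)drim-7-ene-11,12-diol | CC1(C)CC[C@@H](O[Si](C)(C)C(C)(C)C)[C@]2(C)[C@@H](CO)C(CO)=CC[C@@H]12 | intermediate
19 | drim-7-ene-1β,11,12-triol | CC1(C)CC[C@@H](O)[C@]2(C)[C@@H](CO)C(CO)=CC[C@@H]12 | intermediate
20 | 11,12-bis(tert-butyldimethylsilyloxy)drim-7-en-1β-ol | CC1(C)CC[C@@H](O)[C@]2(C)[C@@H](CO[Si](C)(C)C(C)(C)C)C(CO[Si](C)(C)C(C)(C)C)=CC[C@@H]12 | intermediate
21 | (E)-4-hydroxycinnamic acid | O=C(O)/C=C/c1ccc(O)cc1 | starting material
22 | tert-butyldimethylsilyl (E)-4-(tert-butyldimethylsilyloxy)cinnamate | CC(C)(C)[Si](C)(C)OC(=O)/C=C/c1ccc(O[Si](C)(C)C(C)(C)C)cc1 | intermediate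
23 | (E)-4-(tert-butyldimethylsilyloxy)cinnamic acid | O=C(O)/C=C/c1ccc(O[Si](C)(C)C(C)(C)C)cc1 | intermediate
24 | (E)-4-(tert-butyldimethylsilyloxy)cinnamic 2,4,6-trichlorobenzoic anhydride | O=C(/C=C/c1ccc(O[Si](C)(C)C(C)(C)C)cc1)OC(=O)c1c(Cl)cc(Cl)cc1Cl | intermediate
25 | 11,12-bis(tert-butyldimethylsilyloxy)drim-7-en-1β-yl (E)-4-(tert-butyldimethylsilyloxy)cinnamate | CC1(C)CC[C@@H](OC(=O)/C=C/c2ccc(O[Si](C)(C)C(C)(C)C)cc2)[C@]2(C)[C@@H](CO[Si](C)(C)C(C)(C)C)C(CO[Si](C)(C)C(C)(C)C)=CC[C@@H]12 | intermediate
26 | 11,12-dihydroxydrim-7-en-1β-yl (E)-4-(tert-butyldimethylsilyloxy)cinnamate | CC1(C)CC[C@@H](OC(=O)/C=C/c2ccc(O[Si](C)(C)C(C)(C)C)cc2)[C@]2(C)[C@@H](CO)C(CO)=CC[C@@H]12 | intermediate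
27 | 11,12-dioxodrim-7-en-1β-yl (E)-4-(tert-butyldimethylsilyloxy)cinnamate | CC1(C)CC[C@@H](OC(=O)/C=C/c2ccc(O[Si](C)(C)C(C)(C)C)cc2)[C@]2(C)[C@@H](C=O)C(C=O)=CC[C@@H]12 | intermediate
28 | 11,12-dioxodrim-7-en-1β-yl (E)-4-hydroxycinnamate (1β-p-coumaroyloxypolygodial; 5α-H, 9α-H, 10β-CH3) | CC1(C)CC[C@@H](OC(=O)/C=C/c2ccc(O)cc2)[C@]2(C)[C@@H](C=O)C(C=O)=CC[C@@H]12 | target

**Step count and risks**

Total step count: 18. Longest linear sequence: 17 (steps 1–13 and 15–18); step 14 is a one-step side branch.

Steps most likely to fail:

Step 4. The vinyl ketone may be consumed before the C4 radical forms, by conjugate reduction through the metal hydride, by ethanolysis of the non-enolisable 1,3-diketone (retro-Claisen), or by oligomerisation. The fallback makes the same C4 radical from a halide instead of from the alkene. Setting out from 8, hydrogen bromide in CH2Cl2 at low temperature would add to the isopropenyl group (Markovnikov) and to the vinyl ketone to give the dibromide 5-(2-bromopropan-2-yl)-6-(3-bromopropanoyl)-2,6-dimethylcyclohex-2-en-1-one F1. Triethylamine at 0 °C would eliminate HBr only from the β-bromo ketone and give the tertiary bromide 6-acryloyl-5-(2-bromopropan-2-yl)-2,6-dimethylcyclohex-2-en-1-one F2. Slow addition of tributyltin hydride with AIBN in benzene at 80 °C would then bring about the same 6-endo Giese cyclisation, forming the same C3–C4 bond and ring A, and come back to the route at 9.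

Step 9. The electron-transfer stage may over-reduce the ester or protonate the radical anion at C8 instead of C6, so that the alkene ends up in the wrong place. The fallback separates saturation of C6=C7 from the deconjugation. Setting out from 14, diimide (potassium azodicarboxylate, AcOH) would reduce only the disubstituted C6=C7 bond and give the conjugated ester methyl 1β-(tert-butyldimethylsilyloxy)drim-8-en-11-oate F3. γ-Deprotonation of this ester at C7 with LDA/HMPA in THF at −78 °C would regenerate dienolate 15 without any reducing agent, and kinetic α-protonation with a hindered proton source at −78 °C would come back to the route at 16.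

Step 10. The ene reaction may be diverted to the C9–H that the ester activates or to the C6 methylene, or the oxidation may run on past the aldehyde. The fallback takes the ester out before the oxidation and moves it to the acetate of the C11 alcohol, where C9–H is no longer acidified and allylic oxidation of this substrate class has the closest precedent. Setting out from 16, LiAlH4 in THF at 0 °C would give the alcohol 1β-(tert-butyldimethylsilyloxy)drim-7-en-11-ol F4. Acetic anhydride with pyridine and DMAP would give 1β-(tert-butyldimethylsilyloxy)drim-7-en-11-yl acetate F5. Selenium dioxide in dioxane would give the enal 1β-(tert-butyldimethylsilyloxy)-12-oxodrim-7-en-11-yl acetate F6. LiAlH4, which reduces the aldehyde and cleaves the acetate in one operation, would come back to the route at 18.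

**Further compounds**

F1 | step 4 | 5-(2-bromopropan-2-yl)-6-(3-bromopropanoyl)-2,6-dimethylcyclohex-2-en-1-one (configuration as in 8) | CC1=CC[C@@H](C(C)(C)Br)[C@](C)(C(=O)CCBr)C1=O
F2 | step 4 | 6-acryloyl-5-(2-bromopropan-2-yl)-2,6-dimethylcyclohex-2-en-1-one (configuration as in 8) | CC1=CC[C@@H](C(C)(C)Br)[C@](C)(C(=O)C=C)C1=O
F3 | step 9 | methyl 1β-(tert-butyldimethylsilyloxy)drim-8-en-11-oate | CC1(C)CC[C@@H](O[Si](C)(C)C(C)(C)C)[C@]2(C)C(C(=O)OC)=C(C)CC[C@@H]12
F4 | step 10 | 1β-(tert-butyldimethylsilyloxy)drim-7-en-11-ol | CC1(C)CC[C@@H](O[Si](C)(C)C(C)(C)C)[C@]2(C)[C@@H](CO)C(C)=CC[C@@H]12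
F5 | step 10 | 1β-(tert-butyldimethylsilyloxy)drim-7-en-11-yl acetate | CC1(C)CC[C@@H](O[Si](C)(C)C(C)(C)C)[C@]2(C)[C@@H](COC(C)=O)C(C)=CC[C@@H]12
F6 | step 10 | 1β-(tert-butyldimethylsilyloxy)-12-oxodrim-7-en-11-yl acetate | CC1(C)CC[C@@H](O[Si](C)(C)C(C)(C)C)[C@]2(C)[C@@H](COC(C)=O)C(C=O)=CC[C@@H]12
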